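**Retrosynthetic overview**
- Octacosanolide (4) is a single 29-membered ring (the ester oxygen plus C1–C28, numbered from the carbonyl carbon) with no stereocentre, so the only problem is ring size.
- Feature used: C1–C9 and C22–C28, with the O–C(=O) link between them, are the sixteen carbons of the 17-membered ring of isoambrettolide (1) cut at its C9=C10 olefin. C10–C21 are the twelve carbons of the 12-membered ring of cyclododecene (2), and 16 + 12 = 28.
- Disconnection 1: 4 ⇒ diene 3 (olefins at C9=C10 and C21=C22) by removing four hydrogens.
- Disconnection 2: 3 ⇒ 1 + 2 by a metathetic ring merge at C9=C10 and C21=C22. The 29-membered ring is the only ring formed, in step 1.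

Key step: step 1

Remark: commercial isoambrettolide is taken as the (E)-isomer and cyclododecene as its E/Z mixture; olefin geometry does not matter because step 2 removes every double bond.

**Step 1**
Reactants: 1 isoambrettolide ((E)-oxacycloheptadec-10-en-2-one); 2 cyclododecene (E/Z mixture)
Product: 3 1-oxacyclononacosa-10,22-dien-2-one (mixture of olefin geometries)
Conditions: RuCl2(=CHPh)(PCy3)(H2IMes) (second-generation Grubbs catalyst, 2 mol%), 1,4-benzoquinone (10 mol%), 2 (3 equiv), CH2Cl2 (0.02 M in 1), 40 °C; ethyl vinyl ether quench before concentration; SiO2 chromatography (hexane, then hexane/EtOAc), bulb-to-bulb distillation to remove 1, preparative size-exclusion chromatography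
Reagents that add atoms: none
Why: The ruthenium alkylidene opens 2 by [2+2] cycloaddition and cycloreversion to a C12 chain ending in a new alkylidene, which cross-metathesises with the C9=C10 olefin of 1, opening the 17-membered ring and forming one of the two new double bonds (C9=C10 or C21=C22 of 3). The alkylidene now at the far end of the 28-carbon chain back-bites on the olefin left by the first opening, so the 29-membered ring is closed by macrocyclic ring-closing metathesis, the second new double bond forms and the carbene is released for the next cycle. The closest known reaction type is ring-expansion metathesis, that is the metathetic co-oligomerisation of low-strain cycloalkenes and unsaturated macrolactones to cyclic oligomers below the critical concentration of the ring–chain equilibrium. No stereocentre is formed, and the E/Z mixture at both new olefins is removed in step 2. The step needs the crossed one-to-one ring rather than unchanged 1, the self-merged 34- and 24-membered rings or higher co-rings; nothing in the substrates biases this, so it rests on reversibility among nearly strain-free rings, an excess of 2 at a concentration just below the onset of chain formation, and recombination and re-equilibration of recovered 1, 2 and wrong-sized unsaturated rings, while the symmetric =CH(CH2)10CH= unit of 2 ensures that either orientation of insertion gives the same constitution. The ring must keep exactly 28 carbons, which 1,4-benzoquinone and the mild temperature should secure by suppressing olefin migration through ruthenium hydride species, and the number of ester groups (none, one or two) lets SiO2 sort the ring families before the monolactones are separated by size.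

**Step 2**
Reactants: 3 1-oxacyclononacosa-10,22-dien-2-one (mixture of olefin geometries)
Product: 4 octacosanolide (1-oxacyclononacosan-2-one)
Conditions: H2 (1 atm), Pd/C (10 wt% Pd), EtOAc, 40 °C; filtration, recrystallisation from acetone
Reagents that add atoms: none
Why: Heterogeneous catalytic hydrogenation should saturate both 1,2-disubstituted olefins whatever their geometry, the saturated lactone carries no group prone to hydrogenolysis, and no stereocentre is created.

**Compound list**
1 | isoambrettolide, (E)-oxacycloheptadec-10-en-2-one | O=C1CCCCCCC/C=C/CCCCCCO1 | starting material
2 | cyclododecene (E/Z mixture, geometry not specified) | C1=CCCCCCCCCCC1 | starting material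
3 | 1-oxacyclononacosa-10,22-dien-2-one (mixture of E and Z at both olefins, geometry not specified) | O=C1CCCCCCCC=CCCCCCCCCCCC=CCCCCCCO1 | intermediate
4 | octacosanolide, 1-oxacyclononacosan-2-one (achiral, no stereocentre) | O=C1CCCCCCCCCCCCCCCCCCCCCCCCCCCO1 | target

**Total step count:** 2
**Longest linear sequence:** 2 steps (both ring olefins are purchased)

**Steps most likely to fail** (the route has only two steps, so both are ranked)

1. Step 1. Three processes may defeat it:
   - Under ring–chain equilibrium most of the lactone is expected to stay as the unchanged 17-membered ring, with the rest spread over self-merged and higher co-rings, so the crossed ring is likely a minor share per pass.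
   - Olefin migration by ruthenium hydride species would shift ring size by single carbons that cannot be separated later.
   - Concentrating the solution while the catalyst is still active would drive chain growth.

   Fallback, setting out from 1 and coming back at 4: the ring is built by one olefination and one macrolactonisation instead of by ring merging. Methanolysis of 1 (NaOMe, MeOH, reflux) should give methyl (E)-16-hydroxyhexadec-9-enoate F1. Dess–Martin oxidation (Dess–Martin periodinane, NaHCO3, CH2Cl2) should convert it into methyl (E)-16-oxohexadec-9-enoate F2. Separately, 12-bromododecan-1-ol and PPh3 (MeCN, reflux) give (12-hydroxydodecyl)triphenylphosphonium bromide F3. Its alkoxide ylide (NaN(SiMe3)2, 2.1 equiv, THF, −78 °C) should add to F2 in a Wittig reaction to give methyl (9E,16Z)-28-hydroxyoctacosa-9,16-dienoate F4. Saponification (LiOH, THF/MeOH/H2O; dilute HCl) gives (9E,16Z)-28-hydroxyoctacosa-9,16-dienoic acid F5. Yamaguchi macrolactonisation (2,4,6-trichlorobenzoyl chloride, Et3N, THF; slow addition to 4-(dimethylamino)pyridine in toluene at reflux, about 1 mM) should close the 29-membered ring as (10E,17Z)-1-oxacyclononacosa-10,17-dien-2-one F6. Hydrogenation of F6 under the conditions of step 2 gives 4.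

2. Step 2. Double-bond migration along the chain on the palladium surface before saturation could bring an olefin next to the lactone oxygen and open the ring by allylic C–O hydrogenolysis. Crystallisation of the waxy product onto the catalyst could also stall the reduction before both olefins are saturated.

   Fallback, setting out from 3 and coming back at 4: metal-free diimide reduction (p-toluenesulfonyl hydrazide, NaOAc, THF/H2O, reflux, repeated charges if needed) transfers hydrogen in a concerted way, without olefin migration or hydrogenolysis. This path makes no new compound (none F0).

**Further compounds**
F1 | step 1 | methyl (E)-16-hydroxyhexadec-9-enoate | COC(=O)CCCCCCC/C=C/CCCCCCO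
F2 | step 1 | methyl (E)-16-oxohexadec-9-enoate | COC(=O)CCCCCCC/C=C/CCCCCC=O
F3 | step 1 | (12-hydroxydodecyl)triphenylphosphonium bromide | OCCCCCCCCCCCC[P+](c1ccccc1)(c1ccccc1)c1ccccc1.[Br-]
F4 | step 1 | methyl (9E,16Z)-28-hydroxyoctacosa-9,16-dienoate | COC(=O)CCCCCCC/C=C/CCCCC/C=C\CCCCCCCCCCCO
F5 | step 1 | (9E,16Z)-28-hydroxyoctacosa-9,16-dienoic acid | OC(=O)CCCCCCC/C=C/CCCCC/C=C\CCCCCCCCCCCO
F6 | step 1 | (10E,17Z)-1-oxacyclononacosa-10,17-dien-2-one | O=C1CCCCCCC/C=C/CCCCC/C=C\CCCCCCCCCCCO1
F0 | step 2 | none | none
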